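What interested me in these runs was a leftover: the L still standing at the end, while G, fed from Z through J, had been feeding X for the whole run.

    G ⇌ L (K1 = 0.35, k1 = 8.5 × 10⁻⁵ s⁻¹, Ea1 = 109 kJ mol⁻¹, ΔH1 = −45.0 kJ mol⁻¹)
    2 J → J2 (k2 = 3.9 × 10⁻⁴ M⁻¹ s⁻¹, Ea2 = 62.0 kJ mol⁻¹)
    J → G (k3 = 0.0010 s⁻¹, Ea3 = 102 kJ mol⁻¹)
    G ⇌ D (K4 = 2.0, k4 = 2.5 × 10⁻⁵ s⁻¹, Ea4 = 95.0 kJ mol⁻¹, ΔH4 = −31.0 kJ mol⁻¹)
    G → X (k5 = 1.2 × 10⁻⁴ s⁻¹, Ea5 = 109 kJ mol⁻¹)
    Z ⇌ J, rate k6*(cs6 - [J]) while solid is left; crystals form when [J] > cs6 (cs6 = 0.10 M, k6 = 9.4 × 10⁻⁴ s⁻¹)
    (constants at 50 °C)

| flask | Z | temperature | time |
|---|---|---|---|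
| Sunday's | 0.12 M | 20 °C | 20 h |
| Saturday's | 0.12 M | 65 °C | 20 h |
| Friday's | 0.12 M | 35 °C | 20 h |
| Thursday's | 0.12 M | 50 °C | 20 h |

- the flask that comes out highest in amount of L, in percent of the Z charged, or "all alike" when all lie within 1.5 percentage points (Sunday's / Saturday's / Friday's / Thursday's / all alike)
- L at the end, in percent of the Z charged, Sunday's
- L at the end, in percent of the Z charged, Saturday's
- L at the end, in percent of the Z charged, Friday's
- L at the end, in percent of the Z charged, Thursday's

- a species is counted by the Z in it: one J2 counts as two
- for a step with 2 of a species take k times the square, and two of it per event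
- given per volume of solution although it is solid: Z
- the constants hold at 50 °C; other temperatures follow from the activation energies and enthalpies
- at the start none of Z is in solution
- what has only dissolved of Z counts as not reacted

**Charge balance.** Z, charged at 0.12 M, was the limiting reagent. What reached L had first passed through J and G, and L stayed joined to G by a reversible step while G leaked away to X. So I treated L as a stock in transit, not as an end point.

**Bench rule.** The habit is to warm a flask until the run spans 5 time constants of the feed, here J → G. With the Arrhenius shift from 50 °C, the run spanned 1.48 of them in Sunday's flask and 11.3 in Friday's flask. The rule therefore rejected Sunday's and passed Friday's, and it raised no objection to going hotter.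

**Where it stops.** The rule watches the feed and not the drain. At 50 °C the ratio of G → X to J → G is 0.120, and it climbs with heat because the activation energy of the drain is higher. G → L and G → X have equal activation energies, so their forward ratio stays 0.708 at any temperature, and warming gives L no edge over X.

**Drain number.** Friday's flask gave 1.20: that is N, the run time multiplied by the rate constant of G → X at the flask's temperature. Sunday's flask gave 0.136, Thursday's 8.64 and Saturday's 52.2. I set the bench rule's border near N of one: Sunday's stood below it, while Thursday's and Saturday's stood far above it. In this reckoning of my own I committed to Friday's as highest, with its feed through and its N between those extremes, and this hand reckoning stopped there without a figure for L.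

**Result.** The forecast gave 3.5% for Sunday's, <0.001% for Saturday's, 17.9% for Friday's and 0.35% for Thursday's, named Friday's highest, and held that “L is only a transient because G→X drains it.”

The simulation put Friday's highest, with 17.9% of L, against 3.54% in Sunday's, 0.347% in Thursday's and 0% in Saturday's. Left until 200 h, Friday's flask held 0.683% of L. Its N at that time is 12.0, more than Thursday's flask reached at its end.

**Second flask.** Saturday's recipe run at 40 °C has N of 2.37, above Friday's and below Thursday's, so I expected L between their results. The computed flask ended at 9.53% of L.

(The numbers of this flask come from no measurement, and the outcome is calculated.)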